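**Retrosynthetic overview**
- Target ⇒ threefold Mitsunobu esterification (inversion at C6 of each alcohol) of a cyclobutane triacid with three molecules of 6-epi-incarvilline.
- Cyclobutane triacid ⇒ key step: nitrogen deletion from an all-trans 5-aryl-2-methylpyrrolidine-2,4-diester; the 1,1-diazene loses N2 and the 1,4-biradical closes the C(aryl)–C(Me)(CO2R) bond with retention.
- Pyrrolidine ⇒ silver-catalysed enantioselective [3+2] cycloaddition of the alanine/vanillin-mesylate azomethine ylide with the disubstituted alkene of dimethyl (2E,6E)-3-methylocta-2,6-dienedioate, then radical epimerisation at C5.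
- 6-epi-Incarvilline ⇒ Pauson–Khand reaction of a carbamate-tethered 1,7-enyne whose single stereocentre comes from a copper-catalysed SN2′ methylation.
- Ring order: alkaloid, piperidine and cyclopentenone rings formed together in the Pauson–Khand step; core, arene (bought) → pyrrolidine → cyclobutane by ring contraction.

Assumption: each chiral ligand is used in the enantiomer that delivers the configuration drawn (sense of induction in step 3 taken from the closest known substrates), and the methyl esters and the aryl mesylate are temporary protecting groups.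

**Fragment 1: 6-epi-incarvilline**

Step 1
Reactants: 1 but-2-yn-1-amine hydrochloride
Product: 2 methyl but-2-yn-1-ylcarbamate
Conditions: ClCO2Me (1.1 equiv), Et3N (2.2 equiv), CH2Cl2, 0 °C → rt
Reagents that add atoms: methyl chloroformate COC(=O)Cl
Why: N-acylation of the primary amine by the chloroformate gives the carbamate that serves as the Pauson–Khand-compatible nitrogen tether and as the latent N-methyl group.

Step 2
Reactants: 2 methyl but-2-yn-1-ylcarbamate; 3 (2E)-1,4-dibromobut-2-ene
Product: 4 methyl N-[(2E)-4-bromobut-2-en-1-yl]-N-(but-2-yn-1-yl)carbamate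
Conditions: NaH (1.1 equiv), 3 (3 equiv), DMF, 0 °C → rt
Reagents that add atoms: none
Why: SN2 N-alkylation of the sodium carbamate by a threefold excess of the symmetrical allylic dibromide gives the mono-substituted (E)-allyl bromide while the excess suppresses double substitution.

Step 3
Reactants: 4 methyl N-[(2E)-4-bromobut-2-en-1-yl]-N-(but-2-yn-1-yl)carbamate
Product: 5 methyl N-(but-2-yn-1-yl)-N-[(2R)-2-methylbut-3-en-1-yl]carbamate
Conditions: MeMgBr (1.3 equiv), CuBr·SMe2 (5 mol%), (Sp)-1-[(S)-α-(dimethylamino)-2-(diphenylphosphino)benzyl]-2-(diphenylphosphino)ferrocene (Taniaphos, 6 mol%), CH2Cl2, −78 °C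
Reagents that add atoms: methylmagnesium bromide C[Mg]Br
Why: Copper-catalysed asymmetric allylic alkylation (SN2′) delivers methyl from the chiral diphosphine–copper complex to the γ-carbon of the allylic bromide, creating the (R)-methyl stereocentre (future C4) and the terminal vinyl group in one operation.

Step 4
Reactants: 5 methyl N-(but-2-yn-1-yl)-N-[(2R)-2-methylbut-3-en-1-yl]carbamate
Product: 7 methyl (4R,4aR)-4,7-dimethyl-6-oxo-1,3,4,4a,5,6-hexahydro-2H-cyclopenta[c]pyridine-2-carboxylate, via alkyne–Co2(CO)6 complex 6 (not isolated)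
Conditions: Co2(CO)8 (1.1 equiv), CH2Cl2, rt; then Me3NO·2H2O (6 equiv), 0 °C → rt
Reagents that add atoms: dicobalt octacarbonyl O=C=[Co](=C=O)(=C=O)(=C=O)[Co](=C=O)(=C=O)(=C=O)=C=O (delivers one carbon monoxide, [C-]#[O+])
Why: Intramolecular Pauson–Khand [2+2+1] cycloaddition of the 1,7-enyne forms the piperidine and cyclopentenone rings together, the allylic methyl sitting equatorial in the chair-like alkene-insertion transition state so that C4a–H is set cis to the C4 methyl (4R,4aR).

Step 5
Reactants: 7 methyl (4R,4aR)-4,7-dimethyl-6-oxo-1,3,4,4a,5,6-hexahydro-2H-cyclopenta[c]pyridine-2-carboxylate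
Product: 9 methyl (4R,4aR,7R,7aS)-4,7-dimethyl-6-oxooctahydro-2H-cyclopenta[c]pyridine-2-carboxylate, via 7-epi ketone 8 (not isolated)
Conditions: H2 (4 atm), 10% Pd/C, EtOAc, rt; filter; then NaOMe (0.2 equiv), MeOH, rt
Reagents that add atoms: none
Why: Heterogeneous hydrogenation adds H2 to the tetrasubstituted enone from the face of the angular C4a–H to give the cis ring fusion (7aS), and methoxide-mediated enolisation then epimerises C7 to the thermodynamically favoured methyl trans to C1 (7R).

Step 6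
Reactants: 9 methyl (4R,4aR,7R,7aS)-4,7-dimethyl-6-oxooctahydro-2H-cyclopenta[c]pyridine-2-carboxylate
Product: 11 (4R,4aR,6S,7R,7aS)-2,4,7-trimethyloctahydro-1H-cyclopenta[c]pyridin-6-ol (6-epi-incarvilline), via hydroxy carbamate 10 (not isolated)
Conditions: LiBH(sec-Bu)3 (1.2 equiv), THF, −78 °C; then LiAlH4 (4 equiv), reflux; Na2SO4·10H2O quench
Reagents that add atoms: none
Why: The bulky trialkylborohydride attacks the cyclopentanone anti to the adjacent C7 methyl to set the 6S carbinol (hydroxyl cis to that methyl), and LiAlH4 then reduces the methyl carbamate to the N-methyl group (carbamate-to-N-methyl reduction).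

**Fragment 2: dipolarophile**

Step 7
Reactants: 12 but-3-en-1-ylmagnesium bromide; 13 methyl but-2-ynoate
Product: 16 methyl (2E)-3-methylhepta-2,6-dienoate, via but-3-en-1-ylcopper 14 (not isolated), via alkenylcopper 15 (not isolated)
Conditions: CuBr·SMe2 (1.05 equiv), THF, −45 °C; then 13, −78 °C; aq NH4Cl, −78 °C → rt
Reagents that add atoms: none
Why: Stereospecific syn-carbocupration of the ynoate at low temperature followed by protonation with retention places the butenyl chain trans to the ester and gives only the (E)-trisubstituted enoate.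

Step 8
Reactants: 16 methyl (2E)-3-methylhepta-2,6-dienoate; 17 methyl acrylate
Product: 18 dimethyl (2E,6E)-3-methylocta-2,6-dienedioate
Conditions: 17 (4 equiv), second-generation Grubbs catalyst (3 mol%), CH2Cl2, 40 °C
Reagents that add atoms: none
Why: Olefin cross-metathesis of the terminal alkene with excess acrylate gives the (E)-disubstituted enoate while the conjugated trisubstituted alkene is inert to the ruthenium carbene.

**Fragment 3: aldehyde**

Step 9
Reactants: 19 2-bromophenol
Product: 20 2-methoxyphenol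
Conditions: NaOMe (4 equiv), CuBr (10 mol%), MeOH/DMF, 110 °C; then aq HCl
Reagents that add atoms: sodium methoxide [Na+].[O-]C
Why: Copper-catalysed Ullmann-type methoxylation of the ortho-bromophenoxide replaces bromide by methoxide.

Step 10
Reactants: 20 2-methoxyphenol; 21 glyoxylic acid
Product: 23 4-hydroxy-3-methoxybenzaldehyde, via mandelic acid 22 (not isolated)
Conditions: NaOH, H2O, 30 °C; then CuSO4 (2 mol%), air, NaOH, 95 °C; then H2SO4, 60 °C
Reagents that add atoms: none
Why: Electrophilic aromatic hydroxyalkylation of the phenoxide by glyoxylate occurs para to the phenoxide oxygen, and copper-catalysed aerobic oxidative decarboxylation of the resulting mandelic acid gives the aldehyde.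

Step 11
Reactants: 23 4-hydroxy-3-methoxybenzaldehyde
Product: 24 4-formyl-2-methoxyphenyl methanesulfonate
Conditions: MsCl (1.2 equiv), Et3N (1.5 equiv), CH2Cl2, 0 °C
Reagents that add atoms: methanesulfonyl chloride CS(=O)(=O)Cl
Why: O-sulfonylation masks the phenol as an electron-withdrawing mesylate that shields the arene from the later trivalent-iodine oxidant and is cleaved by hydroxide.

**Core and endgame**

Step 12
Reactants: 24 4-formyl-2-methoxyphenyl methanesulfonate; 25 methyl L-alaninate hydrochloride; 18 dimethyl (2E,6E)-3-methylocta-2,6-dienedioate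
Product: 27 dimethyl (2S,3S,4S,5R)-5-[3-methoxy-4-(methanesulfonyloxy)phenyl]-3-[(3E)-5-methoxy-3-methyl-5-oxopent-3-en-1-yl]-2-methylpyrrolidine-2,4-dicarboxylate, via imine 26 (not isolated)
Conditions: Et3N (1.05 equiv), MgSO4, CH2Cl2, rt; filter, concentrate; then 18 (1.2 equiv), AgOAc (5 mol%), QUINAP (5.5 mol%, enantiomer delivering 27), i-Pr2NEt (10 mol%), THF, −20 °C → rt
Reagents that add atoms: none
Why: Condensation gives the α-imino ester, whose N-metalated azomethine ylide on monovalent silver with the chiral P,N-ligand undergoes an endo-selective enantioselective 1,3-dipolar cycloaddition with the more reactive disubstituted (E)-enoate, the alanine carbon bonding to the β-carbon, which sets the quaternary C2, C3 and C4 in the required absolute configuration and C5 cis to the C4 ester.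

Step 13
Reactants: 27 dimethyl (2S,3S,4S,5R)-5-[3-methoxy-4-(methanesulfonyloxy)phenyl]-3-[(3E)-5-methoxy-3-methyl-5-oxopent-3-en-1-yl]-2-methylpyrrolidine-2,4-dicarboxylate
Product: 29 dimethyl (2S,3S,4S,5S)-5-[3-methoxy-4-(methanesulfonyloxy)phenyl]-3-[(3E)-5-methoxy-3-methyl-5-oxopent-3-en-1-yl]-2-methylpyrrolidine-2,4-dicarboxylate, via C5 radical 28 (not isolated)
Conditions: [Ir{dF(CF3)ppy}2(dtbpy)]PF6 (1 mol%), 2,4,6-triisopropylbenzenethiol (20 mol%), MeCN, blue LEDs (450 nm), rt
Reagents that add atoms: none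
Why: Proposed new method: reversible hydrogen-atom abstraction of the benzylic α-amino C5–H by the photogenerated thiyl radical gives a planar radical that the thiol re-hydrogenates until the thermodynamically preferred isomer with every vicinal pair trans (aryl trans to the C4 ester) accumulates, the closest known reaction being photoredox/thiol epimerisation of α-amino stereocentres in saturated nitrogen heterocycles.

Step 14
Reactants: 29 dimethyl (2S,3S,4S,5S)-5-[3-methoxy-4-(methanesulfonyloxy)phenyl]-3-[(3E)-5-methoxy-3-methyl-5-oxopent-3-en-1-yl]-2-methylpyrrolidine-2,4-dicarboxylate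
Product: 32 dimethyl (1R,2S,3S,4S)-2-[3-methoxy-4-(methanesulfonyloxy)phenyl]-4-[(3E)-5-methoxy-3-methyl-5-oxopent-3-en-1-yl]-1-methylcyclobutane-1,3-dicarboxylate, via isodiazene 30 (not isolated), via 1,4-biradical 31 (not isolated)
Conditions: PhI(OH)OTs (2.5 equiv), NH2CO2NH4 (8 equiv), CF3CH2OH, 80 °C
Reagents that add atoms: none
Why: Iodonitrene transfer to the secondary amine gives a 1,1-diazene that loses N2 to a singlet 1,4-biradical, which recombines faster than bond rotation so that the C(aryl)–C(methyl) bond forms with retention at both termini and the all-trans cyclobutane results (nitrogen-deletion ring contraction).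

Step 15
Reactants: 32 dimethyl (1R,2S,3S,4S)-2-[3-methoxy-4-(methanesulfonyloxy)phenyl]-4-[(3E)-5-methoxy-3-methyl-5-oxopent-3-en-1-yl]-1-methylcyclobutane-1,3-dicarboxylate
Product: 33 (1R,2S,3S,4S)-4-[(3E)-4-carboxy-3-methylbut-3-en-1-yl]-2-(4-hydroxy-3-methoxyphenyl)-1-methylcyclobutane-1,3-dicarboxylic acid
Conditions: LiOH·H2O (15 equiv), 1,4-dioxane/MeOH/H2O, 80 °C; then 1 M HCl
Reagents that add atoms: lithium hydroxide [Li+].[OH-]
Why: Saponification hydrolyses the three methyl esters and cleaves the aryl mesylate, the only enolisable ring stereocentre already being in the thermodynamically favoured trans arrangement.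

Step 16
Reactants: 33 (1R,2S,3S,4S)-4-[(3E)-4-carboxy-3-methylbut-3-en-1-yl]-2-(4-hydroxy-3-methoxyphenyl)-1-methylcyclobutane-1,3-dicarboxylic acid; 11 (4R,4aR,6S,7R,7aS)-2,4,7-trimethyloctahydro-1H-cyclopenta[c]pyridin-6-ol (three molecules of 11 enter the product, one per carboxylic acid)
Product: 34 tris[(4R,4aR,6R,7R,7aS)-2,4,7-trimethyloctahydro-1H-cyclopenta[c]pyridin-6-yl] ester of 33 (CNP0251577.2)
Conditions: 11 (3.6 equiv), PPh3 (4.5 equiv), DIAD (4.5 equiv), THF, 0 °C → rt
Reagents that add atoms: second molecule of 6-epi-incarvilline 11 O[C@H]1C[C@H]2[C@H](CN(C)C[C@@H]2C)[C@H]1C; third molecule of 6-epi-incarvilline 11 O[C@H]1C[C@H]2[C@H](CN(C)C[C@@H]2C)[C@H]1C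
Why: Threefold Mitsunobu esterification, chemoselective for the carboxylic acids over the far less acidic phenol, proceeds by SN2 displacement at C6 of the activated alcohol so that each 6S carbinol is inverted to the 6R ester of the target.

**Compound list**
1 | but-2-yn-1-amine hydrochloride | CC#CCN.Cl | starting material
2 | methyl but-2-yn-1-ylcarbamate | CC#CCNC(=O)OC | intermediate
3 | (2E)-1,4-dibromobut-2-ene | BrC/C=C/CBr | starting material
4 | methyl N-[(2E)-4-bromobut-2-en-1-yl]-N-(but-2-yn-1-yl)carbamate | CC#CCN(C/C=C/CBr)C(=O)OC | intermediate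
5 | methyl N-(but-2-yn-1-yl)-N-[(2R)-2-methylbut-3-en-1-yl]carbamate | CC#CCN(C[C@@H](C=C)C)C(=O)OC | intermediate
6 | hexacarbonyldicobalt complex of the alkyne of 5 | CC12[Co]3(=C=O)(=C=O)(=C=O)[Co]1(=C=O)(=C=O)(=C=O)C23CN(C[C@@H](C=C)C)C(=O)OC | intermediate
7 | methyl (4R,4aR)-4,7-dimethyl-6-oxo-1,3,4,4a,5,6-hexahydro-2H-cyclopenta[c]pyridine-2-carboxylate | O=C1C[C@H]2C(CN(C(=O)OC)C[C@@H]2C)=C1C | intermediate
8 | methyl (4R,4aR,7S,7aS)-4,7-dimethyl-6-oxooctahydro-2H-cyclopenta[c]pyridine-2-carboxylate | O=C1C[C@H]2[C@H](CN(C(=O)OC)C[C@@H]2C)[C@@H]1C | intermediate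
9 | methyl (4R,4aR,7R,7aS)-4,7-dimethyl-6-oxooctahydro-2H-cyclopenta[c]pyridine-2-carboxylate | O=C1C[C@H]2[C@H](CN(C(=O)OC)C[C@@H]2C)[C@H]1C | intermediate
10 | methyl (4R,4aR,6S,7R,7aS)-6-hydroxy-4,7-dimethyloctahydro-2H-cyclopenta[c]pyridine-2-carboxylate | O[C@H]1C[C@H]2[C@H](CN(C(=O)OC)C[C@@H]2C)[C@H]1C | intermediate
11 | (4R,4aR,6S,7R,7aS)-2,4,7-trimethyloctahydro-1H-cyclopenta[c]pyridin-6-ol (6-epi-incarvilline) | O[C@H]1C[C@H]2[C@H](CN(C)C[C@@H]2C)[C@H]1C | intermediate
12 | but-3-en-1-ylmagnesium bromide | C=CCC[Mg]Br | starting material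
13 | methyl but-2-ynoate | CC#CC(=O)OC | starting material
14 | but-3-en-1-ylcopper | C=CCC[Cu] | intermediate
15 | methyl (2Z)-2-cuprio-3-methylhepta-2,6-dienoate | C=CCC/C(C)=C(\[Cu])C(=O)OC | intermediate
16 | methyl (2E)-3-methylhepta-2,6-dienoate | C=CCC/C(C)=C/C(=O)OC | intermediate
17 | methyl acrylate | C=CC(=O)OC | starting material
18 | dimethyl (2E,6E)-3-methylocta-2,6-dienedioate | COC(=O)/C=C/CC/C(C)=C/C(=O)OC | intermediate
19 | 2-bromophenol | Oc1ccccc1Br | starting material
20 | 2-methoxyphenol (guaiacol) | COc1ccccc1O | intermediate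
21 | glyoxylic acid | O=CC(=O)O | starting material
22 | 2-hydroxy-2-(4-hydroxy-3-methoxyphenyl)acetic acid (racemic) | COc1cc(C(O)C(=O)O)ccc1O | intermediate
23 | 4-hydroxy-3-methoxybenzaldehyde (vanillin) | COc1cc(C=O)ccc1O | intermediate
24 | 4-formyl-2-methoxyphenyl methanesulfonate | COc1cc(C=O)ccc1OS(C)(=O)=O | intermediate
25 | methyl L-alaninate hydrochloride | C[C@H](N)C(=O)OC.Cl | starting material
26 | methyl (2S)-2-{(E)-[3-methoxy-4-(methanesulfonyloxy)benzylidene]amino}propanoate | COC(=O)[C@H](C)/N=C/c1ccc(OS(C)(=O)=O)c(OC)c1 | intermediate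
27 | dimethyl (2S,3S,4S,5R)-5-[3-methoxy-4-(methanesulfonyloxy)phenyl]-3-[(3E)-5-methoxy-3-methyl-5-oxopent-3-en-1-yl]-2-methylpyrrolidine-2,4-dicarboxylate | COc1cc([C@H]2[C@@H](C(=O)OC)[C@H](CC/C(C)=C/C(=O)OC)[C@@](N2)(C)C(=O)OC)ccc1OS(C)(=O)=O | intermediate
28 | C5-centred α-amino benzylic radical of 27 | COc1cc([C]2[C@@H](C(=O)OC)[C@H](CC/C(C)=C/C(=O)OC)[C@@](N2)(C)C(=O)OC)ccc1OS(C)(=O)=O | intermediate
29 | dimethyl (2S,3S,4S,5S)-5-[3-methoxy-4-(methanesulfonyloxy)phenyl]-3-[(3E)-5-methoxy-3-methyl-5-oxopent-3-en-1-yl]-2-methylpyrrolidine-2,4-dicarboxylate | COc1cc([C@@H]2[C@@H](C(=O)OC)[C@H](CC/C(C)=C/C(=O)OC)[C@@](N2)(C)C(=O)OC)ccc1OS(C)(=O)=O | intermediate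
30 | 1,1-diazene (isodiazene) of 29 | COc1cc([C@@H]2[C@@H](C(=O)OC)[C@H](CC/C(C)=C/C(=O)OC)[C@@]([N+]2=[N-])(C)C(=O)OC)ccc1OS(C)(=O)=O | intermediate
31 | 1,4-biradical formed from 30 by loss of N2 | COc1cc([CH][C@@H](C(=O)OC)[C@H](CC/C(C)=C/C(=O)OC)[C](C)C(=O)OC)ccc1OS(C)(=O)=O | intermediate
32 | dimethyl (1R,2S,3S,4S)-2-[3-methoxy-4-(methanesulfonyloxy)phenyl]-4-[(3E)-5-methoxy-3-methyl-5-oxopent-3-en-1-yl]-1-methylcyclobutane-1,3-dicarboxylate | COc1cc([C@@H]2[C@@H](C(=O)OC)[C@H](CC/C(C)=C/C(=O)OC)[C@@]2(C)C(=O)OC)ccc1OS(C)(=O)=O | intermediate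
33 | (1R,2S,3S,4S)-4-[(3E)-4-carboxy-3-methylbut-3-en-1-yl]-2-(4-hydroxy-3-methoxyphenyl)-1-methylcyclobutane-1,3-dicarboxylic acid | COc1cc([C@@H]2[C@@H](C(=O)O)[C@H](CC/C(C)=C/C(=O)O)[C@@]2(C)C(=O)O)ccc1O | intermediate
34 | tris[(4R,4aR,6R,7R,7aS)-2,4,7-trimethyloctahydro-1H-cyclopenta[c]pyridin-6-yl] ester of 33 (CNP0251577.2) | COc1cc([C@@H]2[C@@H](C(=O)O[C@@H]3C[C@H]4[C@H](CN(C)C[C@@H]4C)[C@H]3C)[C@H](CC/C(C)=C/C(=O)O[C@@H]3C[C@H]4[C@H](CN(C)C[C@@H]4C)[C@H]3C)[C@@]2(C)C(=O)O[C@@H]2C[C@H]3[C@H](CN(C)C[C@@H]3C)[C@H]2C)ccc1O | target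

**Totals**
Total step count: 16. Longest linear sequence: 8 steps (steps 9–16, from 2-bromophenol); the alkaloid branch is 7 steps (steps 1–6 and 16).

**Steps most likely to fail, with fallbacks**

Step 13 is the least precedented step. It relies on the all-trans isomer being clearly the more stable one and on the thiyl radical leaving the trisubstituted enoate alone. The fallback sets out from 27 and equilibrates C5 by a polar ring opening instead: LiBr and DBU in toluene at 90 °C cleave the C4–C5 bond by retro-Mannich reaction to the acyclic imine dimethyl (2S,3S)-2-{(E)-[3-methoxy-4-(methanesulfonyloxy)benzylidene]amino}-3-[(3E)-5-methoxy-3-methyl-5-oxopent-3-en-1-yl]-2-methylpentanedioate F2. Mannich re-closure under thermodynamic control gives 29, where the route is rejoined.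

Step 14 may lose material to β-scission of the biradical (giving two alkenes) or to oxidation of the arene by the trivalent-iodine reagent. The fallback sets out from 29 and builds the 1,1-diazene stepwise without an iodonitrene. Nitrosation (t-BuONO, CH2Cl2) gives dimethyl (2S,3S,4S,5S)-5-[3-methoxy-4-(methanesulfonyloxy)phenyl]-3-[(3E)-5-methoxy-3-methyl-5-oxopent-3-en-1-yl]-2-methyl-1-nitrosopyrrolidine-2,4-dicarboxylate F3. Reduction (Zn, AcOH) gives the corresponding 1-aminopyrrolidine, dimethyl (2S,3S,4S,5S)-1-amino-5-[3-methoxy-4-(methanesulfonyloxy)phenyl]-3-[(3E)-5-methoxy-3-methyl-5-oxopent-3-en-1-yl]-2-methylpyrrolidine-2,4-dicarboxylate F4. Oxidation of the N-amino group with PhI(OAc)2 at −20 °C → rt forms isodiazene 30, which loses N2 and returns to the route at 32.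

Step 12 combines a hindered α-methyl ylide with a β-alkyl enoate under asymmetric catalysis, so rate and enantioselectivity are both at risk. The fallback sets out from 24 (with 25 and 18) and drops the chiral catalyst. The more reactive N-lithiated ylide (LiBr, DBU, THF, rt) gives the racemic endo adduct, that is 27 together with its enantiomer dimethyl (2R,3R,4R,5S)-5-[3-methoxy-4-(methanesulfonyloxy)phenyl]-3-[(3E)-5-methoxy-3-methyl-5-oxopent-3-en-1-yl]-2-methylpyrrolidine-2,4-dicarboxylate F1. Preparative chromatography on a chiral stationary phase separates the two, and the route is rejoined at 27.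

**Further compounds**
F1 | step 12 | dimethyl (2R,3R,4R,5S)-5-[3-methoxy-4-(methanesulfonyloxy)phenyl]-3-[(3E)-5-methoxy-3-methyl-5-oxopent-3-en-1-yl]-2-methylpyrrolidine-2,4-dicarboxylate (enantiomer of 27) | COc1cc([C@@H]2[C@H](C(=O)OC)[C@@H](CC/C(C)=C/C(=O)OC)[C@](N2)(C)C(=O)OC)ccc1OS(C)(=O)=O
F2 | step 13 | dimethyl (2S,3S)-2-{(E)-[3-methoxy-4-(methanesulfonyloxy)benzylidene]amino}-3-[(3E)-5-methoxy-3-methyl-5-oxopent-3-en-1-yl]-2-methylpentanedioate | COC(=O)C[C@H](CC/C(C)=C/C(=O)OC)[C@@](/N=C/c1ccc(OS(C)(=O)=O)c(OC)c1)(C)C(=O)OC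
F3 | step 14 | dimethyl (2S,3S,4S,5S)-5-[3-methoxy-4-(methanesulfonyloxy)phenyl]-3-[(3E)-5-methoxy-3-methyl-5-oxopent-3-en-1-yl]-2-methyl-1-nitrosopyrrolidine-2,4-dicarboxylate | COc1cc([C@@H]2[C@@H](C(=O)OC)[C@H](CC/C(C)=C/C(=O)OC)[C@@](N2N=O)(C)C(=O)OC)ccc1OS(C)(=O)=O
F4 | step 14 | dimethyl (2S,3S,4S,5S)-1-amino-5-[3-methoxy-4-(methanesulfonyloxy)phenyl]-3-[(3E)-5-methoxy-3-methyl-5-oxopent-3-en-1-yl]-2-methylpyrrolidine-2,4-dicarboxylate | COc1cc([C@@H]2[C@@H](C(=O)OC)[C@H](CC/C(C)=C/C(=O)OC)[C@@](N2N)(C)C(=O)OC)ccc1OS(C)(=O)=O
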